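(All runs are simulated from invented constants; scatter was added.)

Find two numbers, and the choice between the flasks follows from them.

* which of the two ends with the longer chains by the average number of monomer units in a chain (chains begun, living or dead) ("neither" if they lie within 10 %) (south / north-west / neither)
* average number of monomer units in a chain (chains begun, living or dead) at the end, south
* average number of monomer units in a chain (chains begun, living or dead) at the end, north-west

| setting | midnight | noon | south | north-west |
|---|---|---|---|---|
| free monomer | 0.19 M | 0.19 M | 0.19 M | 0.19 M |
| protic impurity | 0.019 M | 0.019 M | 0.0190 M | 0.0190 M |
| initiator | 6.2 mM | 9.7 mM | 4.4 mM | 4.4 mM |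
| remark | run made earlier | run made earlier |  |  |
| time |  |  | 2.5 h | 5.0 h |

| midnight: time / h | midnight: monomer in chains / % | noon: time / h | noon: monomer in chains / % |
|---|---|---|---|
| 0.667 | 23.3 | 0.333 | 20.7 |
| 1.33 | 37.8 | 0.833 | 39.2 |
| 2.00 | 48.3 | 1.50 | 54.7 |
| 2.50 | 53.0 | 2.50 | 67.5 |

(readings scatter by 0.5 percentage points)

- the average divides the monomer in chains by the number of chains begun, living and dead together
- the earlier runs were read with a standard deviation of 0.5 percentage points
- the earlier runs do not show the number of chains; that part of a forecast is a guess

South and north-west have the same charge and differ in reading time, so compare them through one ratio. Divide [free monomer] by [initiator] as charged and call this the ceiling, 43.2 units per initiator. Now follow one molecule of free monomer: at the end it lies in a chain or it doesn't, and the readings give the chance that it does. The average length (number-average degree of polymerisation) is the ceiling times that chance, provided each initiator begins one chain, which is my guess.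

Get the chance from the last readings, both at 2.50 h. Take the logarithm of the inverse of the part not in chains and divide it by [initiator]: the midnight run reads 0.122 mM⁻¹, the noon run 0.116 mM⁻¹. Taking that logarithm as proportional to [initiator], scale each run to south's charge, which gives 41.5 % and 39.9 %. Their mean is 40.7 %, so my south length is 17.6.

For north-west, extrapolate past every reading. In the midnight run, time grew to nearly twice its value from 1.33 h to 2.50 h, and the logarithm grew by a factor of 1.59. Apply that factor to south as an estimate: my chance for north-west is 56.4 % and my length 24.4, longer than my south length by more than the margin.

The forecast also names north-west, with 17.5 (13.5 to 19.5) for south and 22.3 (15 to 26) for north-west, a north-west value below my length, and it warns: “The chain count was never measured.”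

The flask gives 18.7 for south and 25.4 for north-west, so north-west ends longer. At 5.00 h north-west holds 0.00437 M of living end and 3.46 × 10⁻⁵ M of spent initiator, together about the 4.4 mM of initiator charged. The ceiling times north-west's 58.4 % of monomer in chains gives 25.2.

    initiator → spent initiator (k = 0.00410 min⁻¹)
    free monomer + initiator → living end + monomer in chains (k = 2.80 M⁻¹ min⁻¹)
    free monomer + living end → monomer in chains + living end, rate k3*[living end]*[free monomer] (k = 1.10 M⁻¹ min⁻¹)
    protic impurity + free monomer → quenched substrate (k = 0.270 M⁻¹ min⁻¹)
    free monomer → uncatalysed product (k = 0.00160 min⁻¹)

Read south at 40 min instead: the ceiling times that flask's 17.2 % in chains gives 7.42, and the computed length is 7.48.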